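**Plan**
- The retrosynthesis cuts O1–C8a and C4–C4a of ring C together: both bonds leave ring A at the adjacent carbons C8a and C4a, which are the two carbons of an aryne, and C2 with its oxygen, C3 and C4 can arrive as one β-oxy amide already attached to ring B.
- Ring A is built from phloroglucinol by two carbamate-directed ortho-metalations (silicon first, then prenyl) and turned into an ortho-silylaryl triflate.
- Ring B receives its 3-methylbut-3-enyl chain by benzyl–allyl coupling and is extended to a β-keto Weinreb amide.
- The only stereocentre, C2, is set by asymmetric transfer hydrogenation of that ketone and is carried through the annulation as a silyl ether, because the C2–O bond is never broken.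
- Ring C closes last but one, and the two acetals are then removed without protic acid.

Key step: step 12

Assumption: the acyl acceptor is an N-methoxy-N-methyl amide and the nucleophile is delivered as its trimethylsilyl ether, so that fluoride frees both partners in a proton-free medium and the ketone stays masked until work-up. The (2S) descriptor is read from the SMILES of the target.

**Step 1**
Reactants: 1 phloroglucinol
Product: 2 3,5-bis(methoxymethoxy)phenol
Conditions: MOMCl (2.0 equiv), iPr2NEt (2.2 equiv), THF, 0 °C → rt; chromatography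
Reagents that add atoms: chloromethyl methyl ether, COCCl
Why: Base-mediated O-alkylation of a phenol with an α-chloro ether (methoxymethyl protection) is routine, and because the three hydroxyls of 1 are equivalent only one bis-ether can form, which should be separable from the mono- and tris-ethers of this statistical reaction.

**Step 2**
Reactants: 2 3,5-bis(methoxymethoxy)phenol
Product: 3 3,5-bis(methoxymethoxy)phenyl N-(propan-2-yl)carbamate
Conditions: iPrNCO (1.3 equiv), Et3N (0.2 equiv), CH2Cl2, rt
Reagents that add atoms: isopropyl isocyanate, CC(C)N=C=O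
Why: Amine-catalysed addition of a phenol to an isocyanate (carbamoylation) should give the N-monoalkyl carbamate, which is the strongest ortho-director on the ring and can later be removed without acid.

**Step 3**
Reactants: 3 3,5-bis(methoxymethoxy)phenyl N-(propan-2-yl)carbamate
Product: 7 3,5-bis(methoxymethoxy)-2-(trimethylsilyl)phenyl N-(propan-2-yl)carbamate, via N-silyl carbamate 4 (not isolated), via aryllithium 5 (not isolated), via bis-silyl carbamate 6 (not isolated)
Conditions: TMSOTf (1.05 equiv), TMEDA (1.1 equiv), Et2O, 0 °C → rt; TMEDA (2 equiv), n-BuLi (2.2 equiv), −78 °C; TMSCl (1.1 equiv), −78 °C → rt; sat. aq. NH4Cl; chromatography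
Reagents that add atoms: chlorotrimethylsilane, C[Si](C)(C)Cl
Why: Directed ortho-metalation in which the N–H is first capped as N-silyl carbamate 4 so that base cannot eliminate the carbamate, n-BuLi/TMEDA then removes the proton at C2 between the carbamate and an acetal oxygen in preference to C4 between the two weaker acetal directors, chlorotrimethylsilane traps aryllithium 5 at −78 °C, and the N–Si bond of 6 is hydrolysed at work-up so that 7 can be purified before the second metalation.

**Step 4**
Reactants: 7 3,5-bis(methoxymethoxy)-2-(trimethylsilyl)phenyl N-(propan-2-yl)carbamate; 8 prenyl bromide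
Product: 12 3,5-bis(methoxymethoxy)-2-(3-methylbut-2-enyl)-6-(trimethylsilyl)phenyl N-(propan-2-yl)carbamate, via N-TBS carbamate 9 (not isolated), via aryllithium 10 (not isolated), via N-TBS prenyl carbamate 11 (not isolated)
Conditions: TBSOTf (1.05 equiv), TMEDA (1.1 equiv), Et2O, 0 °C → rt; TMEDA (2 equiv), n-BuLi (2.2 equiv), −78 °C; CuBr·SMe2 (10 mol%), THF, then 8, −78 → 0 °C; 5% aq. citric acid, 0 °C → rt
Reagents that add atoms: none
Why: A second directed ortho-metalation at C6, the only position still flanked by the carbamate, followed by copper-catalysed allylic substitution at the unhindered primary carbon of prenyl bromide should give the linear prenyl arene; nitrogen is capped here with the bulkier tert-butyldimethylsilyl group (9) because the arylmetal formed from 10 is warmed to 0 °C and a trimethylsilyl group on nitrogen could shift to the neighbouring carbanion, and silicon is placed on the ring before prenyl so that no benzylic-allylic CH2 sits next to the carbamate while a lithium base is present.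

**Step 5**
Reactants: 12 3,5-bis(methoxymethoxy)-2-(3-methylbut-2-enyl)-6-(trimethylsilyl)phenyl N-(propan-2-yl)carbamate
Product: 14 3,5-bis(methoxymethoxy)-2-(3-methylbut-2-enyl)-6-(trimethylsilyl)phenyl trifluoromethanesulfonate, via phenol 13 (not isolated)
Conditions: Et2NH (1.25 equiv), DBU (1.5 equiv), MeCN, 40 °C; then PhNTf2 (1.5 equiv), 40 °C
Reagents that add atoms: N-phenylbis(trifluoromethanesulfonimide), O=S(=O)(N(c1ccccc1)S(=O)(=O)C(F)(F)F)C(F)(F)F
Why: Base-induced elimination of the N–H carbamate to the phenoxide of 13 and isopropyl isocyanate (trapped by diethylamine as a urea) does not need access to the crowded carbonyl, and O-sulfonylation of the phenoxide by PhNTf2 in the same flask is the established one-pot route to ortho-silylaryl triflates.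

**Step 6**
Reactants: 15 3-(chloromethyl)-4-methoxybenzaldehyde
Product: 16 2-[3-(chloromethyl)-4-methoxyphenyl]-1,3-dioxolane
Conditions: ethylene glycol (3 equiv), p-TsOH·H2O (2 mol%), toluene, reflux, Dean–Stark
Reagents that add atoms: ethylene glycol, OCCO
Why: Acid-catalysed acetalisation with azeotropic removal of water should mask the aldehyde as a dioxolane while the benzylic chloride, which does not ionise in toluene, is left untouched.

**Step 7**
Reactants: 16 2-[3-(chloromethyl)-4-methoxyphenyl]-1,3-dioxolane; 17 2-methylallylmagnesium chloride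
Product: 19 4-methoxy-3-(3-methylbut-3-enyl)benzaldehyde, via dioxolane 18 (not isolated)
Conditions: 17 (1.3 equiv), CuI (5 mol%), THF, −20 °C → rt; sat. aq. NH4Cl; crude 18, PPTS (10 mol%), acetone/H2O, 50 °C
Reagents that add atoms: water, O
Why: Copper-catalysed sp3–sp3 cross-coupling of a benzylic chloride with an allylic Grignard reagent (both ends of the 2-methylallyl nucleophile give the same product) should build the 3-methylbut-3-enyl chain, and the electron-rich aryl dioxolane is then hydrolysed by an acid weak enough to leave the 1,1-disubstituted alkene unhydrated.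

**Step 8**
Reactants: 19 4-methoxy-3-(3-methylbut-3-enyl)benzaldehyde
Product: 20 rac-3-hydroxy-N-methoxy-3-[4-methoxy-3-(3-methylbut-3-enyl)phenyl]-N-methylpropanamide
Conditions: N-methoxy-N-methylacetamide (1.3 equiv), LiN(iPr)2 (1.3 equiv), THF, −78 °C; then 19, −78 °C; sat. aq. NH4Cl
Reagents that add atoms: N-methoxy-N-methylacetamide, CC(=O)N(C)OC
Why: Aldol addition of the lithium enolate of an acetamide to a non-enolisable aromatic aldehyde at low temperature is well known and gives the racemic β-hydroxy Weinreb amide, whose carbinol configuration is set later.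

**Step 9**
Reactants: 20 rac-3-hydroxy-N-methoxy-3-[4-methoxy-3-(3-methylbut-3-enyl)phenyl]-N-methylpropanamide
Product: 21 N-methoxy-3-[4-methoxy-3-(3-methylbut-3-enyl)phenyl]-N-methyl-3-oxopropanamide
Conditions: Dess–Martin periodinane (1.2 equiv), CH2Cl2, 0 °C → rt
Reagents that add atoms: none
Why: Dess–Martin oxidation of a secondary benzylic alcohol under neutral conditions should give the β-keto amide without touching the alkene or the N–O bond.

**Step 10**
Reactants: 21 N-methoxy-3-[4-methoxy-3-(3-methylbut-3-enyl)phenyl]-N-methyl-3-oxopropanamide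
Product: 22 (3S)-3-hydroxy-N-methoxy-3-[4-methoxy-3-(3-methylbut-3-enyl)phenyl]-N-methylpropanamide
Conditions: RuCl[(S,S)-TsDPEN](p-cymene) (1 mol%), HCO2H/Et3N (5:2), CH2Cl2, 30 °C
Reagents that add atoms: none
Why: Noyori–Ikariya asymmetric transfer hydrogenation reduces the aryl ketone through a six-membered outer-sphere transition state in which the aryl group lies under the η6-arene, so the (S,S)-ligand should deliver hydride to the face that gives the (S)-alcohol as it does with acetophenone, while isolated alkenes are inert.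

**Step 11**
Reactants: 22 (3S)-3-hydroxy-N-methoxy-3-[4-methoxy-3-(3-methylbut-3-enyl)phenyl]-N-methylpropanamide
Product: 23 (3S)-N-methoxy-3-[4-methoxy-3-(3-methylbut-3-enyl)phenyl]-N-methyl-3-(trimethylsilyloxy)propanamide
Conditions: TMSCl (1.3 equiv), imidazole (2 equiv), CH2Cl2, 0 °C; filtration through Et3N-deactivated silica
Reagents that add atoms: chlorotrimethylsilane, C[Si](C)(C)Cl
Why: O-Silylation of a secondary alcohol with TMSCl/imidazole is routine, leaves the carbinol configuration untouched and replaces the O–H by an O–Si bond that fluoride can cleave without releasing a proton.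

**Step 12**
Reactants: 14 3,5-bis(methoxymethoxy)-2-(3-methylbut-2-enyl)-6-(trimethylsilyl)phenyl trifluoromethanesulfonate; 23 (3S)-N-methoxy-3-[4-methoxy-3-(3-methylbut-3-enyl)phenyl]-N-methyl-3-(trimethylsilyloxy)propanamide
Product: 28 (2S)-2-[4-methoxy-3-(3-methylbut-3-enyl)phenyl]-5,7-bis(methoxymethoxy)-8-(3-methylbut-2-enyl)chroman-4-one, via aryne 24 (not isolated), via cesium alkoxide 25 (not isolated), via arylcesium 26 (not isolated), via tetrahedral adduct 27 (not isolated)
Conditions: 23 (1.3 equiv), CsF (3 equiv), 18-crown-6 (3 equiv), THF, 0 °C; 14 added over 1 h, → rt; then pH 7 phosphate buffer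
Reagents that add atoms: none
Why: Proposed new method: fluoride strips the C-silyl group of 14 to release aryne 24 and the O-silyl group of 23 to release alkoxide 25 in a medium that holds no O–H proton; 25 adds to the aryne carbon C8a, the aryl anion 26 formed at C4a attacks the Weinreb amide carbonyl, and the tetrahedral cesium alkoxide 27 persists until the buffered quench releases ketone 28. The closest known reaction types are the fluoride-triggered annulation of arynes with salicylate esters to xanthones and the insertion of arynes into alcohol O–H bonds, whereas an aliphatic β-oxido amide as annulation partner has no precedent. Ring C closes by a 6-exo-trig acyl addition of the C4a anion to C4, right after the intermolecular O1–C8a bond has formed. No stereocentre is created, since the C2–O bond is never broken and the (S) configuration from step 10 is carried through, while the C4 centre of 27 is lost on collapse. The step needs alkoxide attack at C8a and not at C4a, which the C5 methoxymethoxy group should secure by polarising the aryne so that the negative charge develops next to the inductively withdrawing oxygen, and it needs acyl capture to outrun protonation, which the proton-free release of the alkoxide from its silyl ether should secure. Keeping the carbonyl masked as 27 also keeps the flavanone away from base, so that no enolate can open ring C and erase C2.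

**Step 13**
Reactants: 28 (2S)-2-[4-methoxy-3-(3-methylbut-3-enyl)phenyl]-5,7-bis(methoxymethoxy)-8-(3-methylbut-2-enyl)chroman-4-one
Product: 30 (2S)-5,7-dihydroxy-2-[4-methoxy-3-(3-methylbut-3-enyl)phenyl]-8-(3-methylbut-2-enyl)chroman-4-one, via bis-silyl ether 29 (not isolated)
Conditions: TMSOTf (4 equiv), 2,2'-bipyridyl (6 equiv), MeCN, 0 °C → rt; then H2O, rt
Reagents that add atoms: none
Why: Cleavage of aryl methoxymethyl ethers by a silyl triflate buffered with 2,2'-bipyridyl passes through aryl silyl ethers 29 that water hydrolyses, so no free strong acid is present that could isomerise or hydrate the 1,1-disubstituted alkene, cyclise the C7 hydroxyl onto the prenyl group or ionise the benzylic C2–O bond.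

**Compound list**
1 | phloroglucinol (benzene-1,3,5-triol) | Oc1cc(O)cc(O)c1 | starting material
2 | 3,5-bis(methoxymethoxy)phenol | COCOc1cc(O)cc(OCOC)c1 | intermediate
3 | 3,5-bis(methoxymethoxy)phenyl N-(propan-2-yl)carbamate | CC(C)NC(=O)Oc1cc(OCOC)cc(OCOC)c1 | intermediate
4 | 3,5-bis(methoxymethoxy)phenyl N-(propan-2-yl)-N-(trimethylsilyl)carbamate | CC(C)N(C(=O)Oc1cc(OCOC)cc(OCOC)c1)[Si](C)(C)C | intermediate (not isolated)
5 | 2-lithio derivative of 4 (lithium between the carbamate and an acetal oxygen) | CC(C)N(C(=O)Oc1cc(OCOC)cc(OCOC)c1[Li])[Si](C)(C)C | intermediate (not isolated)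
6 | 3,5-bis(methoxymethoxy)-2-(trimethylsilyl)phenyl N-(propan-2-yl)-N-(trimethylsilyl)carbamate | CC(C)N(C(=O)Oc1cc(OCOC)cc(OCOC)c1[Si](C)(C)C)[Si](C)(C)C | intermediate (not isolated)
7 | 3,5-bis(methoxymethoxy)-2-(trimethylsilyl)phenyl N-(propan-2-yl)carbamate | CC(C)NC(=O)Oc1cc(OCOC)cc(OCOC)c1[Si](C)(C)C | intermediate
8 | prenyl bromide (1-bromo-3-methylbut-2-ene) | CC(C)=CCBr | starting material
9 | 3,5-bis(methoxymethoxy)-2-(trimethylsilyl)phenyl N-[tert-butyl(dimethyl)silyl]-N-(propan-2-yl)carbamate | CC(C)N(C(=O)Oc1cc(OCOC)cc(OCOC)c1[Si](C)(C)C)[Si](C)(C)C(C)(C)C | intermediate (not isolated)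
10 | 6-lithio derivative of 9 (lithium between the carbamate and the other acetal oxygen) | CC(C)N(C(=O)Oc1c([Li])c(OCOC)cc(OCOC)c1[Si](C)(C)C)[Si](C)(C)C(C)(C)C | intermediate (not isolated)
11 | 3,5-bis(methoxymethoxy)-2-(3-methylbut-2-enyl)-6-(trimethylsilyl)phenyl N-[tert-butyl(dimethyl)silyl]-N-(propan-2-yl)carbamate | CC(C)N(C(=O)Oc1c(CC=C(C)C)c(OCOC)cc(OCOC)c1[Si](C)(C)C)[Si](C)(C)C(C)(C)C | intermediate (not isolated)
12 | 3,5-bis(methoxymethoxy)-2-(3-methylbut-2-enyl)-6-(trimethylsilyl)phenyl N-(propan-2-yl)carbamate | CC(C)NC(=O)Oc1c(CC=C(C)C)c(OCOC)cc(OCOC)c1[Si](C)(C)C | intermediate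
13 | 3,5-bis(methoxymethoxy)-2-(3-methylbut-2-enyl)-6-(trimethylsilyl)phenol | CC(C)=CCc1c(O)c([Si](C)(C)C)c(OCOC)cc1OCOC | intermediate (not isolated)
14 | 3,5-bis(methoxymethoxy)-2-(3-methylbut-2-enyl)-6-(trimethylsilyl)phenyl trifluoromethanesulfonate | CC(C)=CCc1c(OCOC)cc(OCOC)c([Si](C)(C)C)c1OS(=O)(=O)C(F)(F)F | intermediate
15 | 3-(chloromethyl)-4-methoxybenzaldehyde | COc1ccc(C=O)cc1CCl | starting material
16 | 2-[3-(chloromethyl)-4-methoxyphenyl]-1,3-dioxolane | COc1ccc(C2OCCO2)cc1CCl | intermediate
17 | 2-methylallylmagnesium chloride | C=C(C)C[Mg]Cl | starting material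
18 | 2-[4-methoxy-3-(3-methylbut-3-enyl)phenyl]-1,3-dioxolane | C=C(C)CCc1cc(C2OCCO2)ccc1OC | intermediate (not isolated)
19 | 4-methoxy-3-(3-methylbut-3-enyl)benzaldehyde | C=C(C)CCc1cc(C=O)ccc1OC | intermediate
20 | rac-3-hydroxy-N-methoxy-3-[4-methoxy-3-(3-methylbut-3-enyl)phenyl]-N-methylpropanamide | C=C(C)CCc1cc(C(O)CC(=O)N(C)OC)ccc1OC | intermediate
21 | N-methoxy-3-[4-methoxy-3-(3-methylbut-3-enyl)phenyl]-N-methyl-3-oxopropanamide | C=C(C)CCc1cc(C(=O)CC(=O)N(C)OC)ccc1OC | intermediate
22 | (3S)-3-hydroxy-N-methoxy-3-[4-methoxy-3-(3-methylbut-3-enyl)phenyl]-N-methylpropanamide | C=C(C)CCc1cc([C@@H](O)CC(=O)N(C)OC)ccc1OC | intermediate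
23 | (3S)-N-methoxy-3-[4-methoxy-3-(3-methylbut-3-enyl)phenyl]-N-methyl-3-(trimethylsilyloxy)propanamide | C=C(C)CCc1cc([C@@H](O[Si](C)(C)C)CC(=O)N(C)OC)ccc1OC | intermediate
24 | 3,5-bis(methoxymethoxy)-6-(3-methylbut-2-enyl)benzyne | CC(C)=CCC1=C(OCOC)C=C(OCOC)C#C1 | intermediate (not isolated)
25 | cesium alkoxide of 22, (S) | C=C(C)CCc1cc([C@@H]([O-])CC(=O)N(C)OC)ccc1OC.[Cs+] | intermediate (not isolated)
26 | (3S)-3-[2-cesio-3,5-bis(methoxymethoxy)-6-(3-methylbut-2-enyl)phenoxy]-N-methoxy-3-[4-methoxy-3-(3-methylbut-3-enyl)phenyl]-N-methylpropanamide | C=C(C)CCc1cc([C@H](CC(=O)N(C)OC)Oc2c(CC=C(C)C)c(OCOC)cc(OCOC)c2[Cs])ccc1OC | intermediate (not isolated)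
27 | cesium (2S)-4-[methoxy(methyl)amino]-2-[4-methoxy-3-(3-methylbut-3-enyl)phenyl]-5,7-bis(methoxymethoxy)-8-(3-methylbut-2-enyl)chroman-4-olate, both C4 epimers | C=C(C)CCc1cc([C@@H]2CC([O-])(N(C)OC)c3c(OCOC)cc(OCOC)c(CC=C(C)C)c3O2)ccc1OC.[Cs+] | intermediate (not isolated)
28 | (2S)-2-[4-methoxy-3-(3-methylbut-3-enyl)phenyl]-5,7-bis(methoxymethoxy)-8-(3-methylbut-2-enyl)chroman-4-one | C=C(C)CCc1cc([C@@H]2CC(=O)c3c(OCOC)cc(OCOC)c(CC=C(C)C)c3O2)ccc1OC | intermediate
29 | (2S)-2-[4-methoxy-3-(3-methylbut-3-enyl)phenyl]-8-(3-methylbut-2-enyl)-5,7-bis(trimethylsilyloxy)chroman-4-one | C=C(C)CCc1cc([C@@H]2CC(=O)c3c(O[Si](C)(C)C)cc(O[Si](C)(C)C)c(CC=C(C)C)c3O2)ccc1OC | intermediate (not isolated)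
30 | (2S)-5,7-dihydroxy-2-[4-methoxy-3-(3-methylbut-3-enyl)phenyl]-8-(3-methylbut-2-enyl)chroman-4-one | C=C(C)CCc1cc([C@@H]2CC(=O)c3c(O)cc(O)c(CC=C(C)C)c3O2)ccc1OC | target

**Step count**
Total: 13 steps. Longest linear sequence: 8 steps (steps 6 to 13, from 15).

**Steps most likely to fail**

Step 12 (proposed new method). What may go wrong is protonation of the aryl anion before it reaches the amide, retro-aldol fragmentation of the alkoxide, or attack of the alkoxide at C4a instead of C8a. The fallback uses known chemistry, sets out from 19 and 14 and returns at 28. Knoevenagel–Doebner condensation of 19 with malonic acid (pyridine, piperidine, 90 °C) should give (E)-3-[4-methoxy-3-(3-methylbut-3-enyl)phenyl]prop-2-enoic acid F1. The known fluoride-mediated C–O insertion of an aryne into a carboxylic acid (14, CsF, THF, sealed tube, 110 °C) should then place the oxygen on C8a and the cinnamoyl group on C4a. This should give (E)-1-[2-hydroxy-4,6-bis(methoxymethoxy)-3-(3-methylbut-2-enyl)phenyl]-3-[4-methoxy-3-(3-methylbut-3-enyl)phenyl]prop-2-en-1-one F2. Oxa-Michael closure of F2 (NaOAc, EtOH, reflux) should give racemic 2-[4-methoxy-3-(3-methylbut-3-enyl)phenyl]-5,7-bis(methoxymethoxy)-8-(3-methylbut-2-enyl)chroman-4-one F3. Preparative HPLC on a cellulose tris(3,5-dimethylphenylcarbamate) phase would separate the enantiomers, and the (2S) enantiomer is 28. In this fallback C2 is fixed by the separation and not by step 10, at the cost of half of the material.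

Step 4. What may go wrong is metalation at C4 between the two acetal oxygens instead of C6, incomplete lithiation of the crowded ring, or allylic substitution at the tertiary end of prenyl bromide. The fallback sets out from 7 and returns at 13, placing the prenyl group by a sigmatropic shift that can only reach the carbon next to the oxygen. Cleavage of the carbamate (Et2NH, DBU, MeCN, 40 °C, aqueous work-up) should give 3,5-bis(methoxymethoxy)-2-(trimethylsilyl)phenol F4. Palladium-catalysed O-alkylation with tert-butyl 2-methylbut-3-en-2-yl carbonate (Pd(PPh3)4, THF, 0 °C) should give 1,5-bis(methoxymethoxy)-3-(2-methylbut-3-en-2-yloxy)-2-(trimethylsilyl)benzene F5. Aromatic Claisen rearrangement of F5 (Eu(fod)3, CHCl3, 60 °C) should move the allyl unit to the one free ortho carbon and give phenol 13, which is triflated with PhNTf2 and DBU as in step 5 to give 14.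

Step 3. What may go wrong is loss of a methoxymethyl group to the silyl triflate used for N-protection, elimination of the carbamate on incomplete N-silylation, or metalation at C4. The fallback sets out from 2 and returns at 13, using a carbamate without N–H so that no silyl triflate is needed, and removing it by reduction. Acylation of 2 (Et2NCOCl, K2CO3, MeCN, reflux) should give 3,5-bis(methoxymethoxy)phenyl N,N-diethylcarbamate F6. Ortho-metalation and silylation (s-BuLi, TMEDA, THF, −78 °C; TMSCl) should give 3,5-bis(methoxymethoxy)-2-(trimethylsilyl)phenyl N,N-diethylcarbamate F7. A second metalation and copper-catalysed prenylation (s-BuLi, TMEDA, −78 °C; CuBr·SMe2, 8) should give 3,5-bis(methoxymethoxy)-2-(3-methylbut-2-enyl)-6-(trimethylsilyl)phenyl N,N-diethylcarbamate F8. Reduction with LiAlH4 (THF, reflux) should free phenol 13, which is triflated as in step 5 to give 14.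

**Further compounds**
F1 | step 12 | (E)-3-[4-methoxy-3-(3-methylbut-3-enyl)phenyl]prop-2-enoic acid | C=C(C)CCc1cc(/C=C/C(=O)O)ccc1OC
F2 | step 12 | (E)-1-[2-hydroxy-4,6-bis(methoxymethoxy)-3-(3-methylbut-2-enyl)phenyl]-3-[4-methoxy-3-(3-methylbut-3-enyl)phenyl]prop-2-en-1-one | C=C(C)CCc1cc(/C=C/C(=O)c2c(O)c(CC=C(C)C)c(OCOC)cc2OCOC)ccc1OC
F3 | step 12 | racemic 2-[4-methoxy-3-(3-methylbut-3-enyl)phenyl]-5,7-bis(methoxymethoxy)-8-(3-methylbut-2-enyl)chroman-4-one | C=C(C)CCc1cc(C2CC(=O)c3c(OCOC)cc(OCOC)c(CC=C(C)C)c3O2)ccc1OC
F4 | step 4 | 3,5-bis(methoxymethoxy)-2-(trimethylsilyl)phenol | COCOc1cc(O)c([Si](C)(C)C)c(OCOC)c1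
F5 | step 4 | 1,5-bis(methoxymethoxy)-3-(2-methylbut-3-en-2-yloxy)-2-(trimethylsilyl)benzene | C=CC(C)(C)Oc1cc(OCOC)cc(OCOC)c1[Si](C)(C)C
F6 | step 3 | 3,5-bis(methoxymethoxy)phenyl N,N-diethylcarbamate | CCN(CC)C(=O)Oc1cc(OCOC)cc(OCOC)c1
F7 | step 3 | 3,5-bis(methoxymethoxy)-2-(trimethylsilyl)phenyl N,N-diethylcarbamate | CCN(CC)C(=O)Oc1cc(OCOC)cc(OCOC)c1[Si](C)(C)C
F8 | step 3 | 3,5-bis(methoxymethoxy)-2-(3-methylbut-2-enyl)-6-(trimethylsilyl)phenyl N,N-diethylcarbamate | CCN(CC)C(=O)Oc1c(CC=C(C)C)c(OCOC)cc(OCOC)c1[Si](C)(C)C
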